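**Retrosynthetic overview**
1. Target 24 ← methanol addition–elimination on vinylogous acyl triflate 23, which fixes the C3 enol ether ← enol triflate formation and oxidation from β-hydroxy ketone 18 ← conjugate borylation–oxidation of enone 16.
2. Mixed ketal carbon C4 (in 16) ← α-chlorination and silver-assisted methanolysis of α-aryloxy enone 13, with 1,3-induction from C6 ← SN2 coupling of phenol 4 with α′-bromo enone 12.
3. The cyclohexenone ring is the only ring built (the arene is carried from 1) ← intramolecular aldol condensation of keto aldehyde 7.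
4. C5–C6 bond and the C6 stereocentre ← enamine-catalysed intermolecular Michael addition of pent-4-enal 5 to methyl vinyl ketone 6 (the fragment union).
5. Phenol 4 ← aromatic Claisen rearrangement of the allyl ether of 3,4-dimethoxyphenol 1.

Assumption: the (R)-diarylprolinol ether shows the usual enamine face selectivity (mirror image of the well-studied (S)-catalyst), so it gives (R)-7.

**Route**

Step 1
Reactants: 1 3,4-dimethoxyphenol; 2 allyl bromide
Product: 3 4-(allyloxy)-1,2-dimethoxybenzene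
Conditions: K2CO3, acetone, reflux
Reagents that add atoms: none
Why: Williamson ether synthesis (SN2 of the phenoxide on the allylic bromide).

Step 2
Reactants: 3 4-(allyloxy)-1,2-dimethoxybenzene
Product: 4 2-allyl-4,5-dimethoxyphenol
Conditions: N,N-diethylaniline, 190 °C
Reagents that add atoms: none
Why: aromatic Claisen rearrangement to the ortho position that is not flanked by a methoxy group, followed by tautomerisation to the phenol.

Step 3
Reactants: 5 pent-4-enal; 6 but-3-en-2-one (methyl vinyl ketone)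
Product: 7 (2R)-2-allyl-5-oxohexanal
Conditions: (R)-2-[methoxy(diphenyl)methyl]pyrrolidine (5 mol%), ethyl 3,4-dihydroxybenzoate (20 mol%), neat, 4 °C
Reagents that add atoms: none
Why: enamine-catalysed intermolecular Michael addition in which the diphenyl(methoxy)methyl group shields one face of the E-enamine, setting the stereocentre that becomes C6 (S) of the target.

Step 4
Reactants: 7 (2R)-2-allyl-5-oxohexanal
Product: 9 (4R)-4-allylcyclohex-2-en-1-one, via aldol adduct 8 (not isolated)
Conditions: LiOH·H2O (0.2 equiv), i-PrOH, 0 °C to rt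
Reagents that add atoms: none
Why: intramolecular aldol condensation of the methyl ketone enolate onto the aldehyde (six-membered ring, irreversible dehydration) under mild base that leaves the stereocentre intact.

Step 5
Reactants: 9 (4R)-4-allylcyclohex-2-en-1-one
Product: 12 (4S)-4-allyl-6-bromocyclohex-2-en-1-one (C6 epimers), via lithium dienolate 10 (not isolated), via silyl dienol ether 11 (not isolated)
Conditions: LiN(iPr)2, THF, −78 °C; Me3SiCl; then N-bromosuccinimide, THF, −78 to 0 °C
Reagents that add atoms: N-bromosuccinimide (O=C1CCC(=O)N1Br)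
Why: kinetic α′-deprotonation gives the cross-conjugated dienolate without touching the γ-hydrogen at the stereocentre, and its silyl dienol ether is brominated at the α′-carbon (electrophilic α-halogenation).

Step 6
Reactants: 12 (4S)-4-allyl-6-bromocyclohex-2-en-1-one; 4 2-allyl-4,5-dimethoxyphenol
Product: 13 (4S)-4-allyl-6-(2-allyl-4,5-dimethoxyphenoxy)cyclohex-2-en-1-one (C6 epimers)
Conditions: Cs2CO3, acetone, 0 °C to rt
Reagents that add atoms: none
Why: SN2 displacement of the activated α-bromo ketone by the caesium phenoxide (Williamson-type); the epimer mixture at C6 is erased in step 7.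

Step 7
Reactants: 13 (4S)-4-allyl-6-(2-allyl-4,5-dimethoxyphenoxy)cyclohex-2-en-1-one
Product: 16 (4S,6R)-4-allyl-6-(2-allyl-4,5-dimethoxyphenoxy)-6-methoxycyclohex-2-en-1-one, via lithium enolate 14 (not isolated), via chloro ketone 15 (not isolated)
Conditions: LiN(iPr)2, THF, −78 °C; N-chlorosuccinimide, −78 °C; then AgOSO2CF3, 2,6-di-tert-butyl-4-methylpyridine, MeOH/CH2Cl2, −78 to −20 °C
Reagents that add atoms: methanol (CO)
Why: enolate chlorination followed by silver-assisted SN1 methanolysis (Koenigs–Knorr type), in which methanol adds to the aryloxy-stabilised oxocarbenium ion along the pseudo-axial trajectory trans to the pseudo-equatorial allyl group (1,3-induction), setting the ketal carbon as 6R; the minor epimer is removed by chromatography.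

Step 8
Reactants: 16 (4S,6R)-4-allyl-6-(2-allyl-4,5-dimethoxyphenoxy)-6-methoxycyclohex-2-en-1-one
Product: 18 (2R,4S)-4-allyl-2-(2-allyl-4,5-dimethoxyphenoxy)-5-hydroxy-2-methoxycyclohexan-1-one (C5 epimers), via boronate 17 (not isolated)
Conditions: CuCl (5 mol%), bis[2-(diphenylphosphino)phenyl] ether (5 mol%), NaOC(CH3)3 (10 mol%), bis(pinacolato)diboron, MeOH (2 equiv), THF, rt; then NaBO3·4H2O, THF/H2O, rt
Reagents that add atoms: sodium perborate tetrahydrate ([Na+].[Na+].O[B-]1(O)OO[B-](O)(O)OO1)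
Why: copper-catalysed conjugate borylation of the enone, chemoselective over the isolated alkenes, then C–B oxidation installs the oxygen at the future C1; the carbinol configuration is irrelevant because it is oxidised in step 12.

Step 9
Reactants: 18 (2R,4S)-4-allyl-2-(2-allyl-4,5-dimethoxyphenoxy)-5-hydroxy-2-methoxycyclohexan-1-one
Product: 19 (2R,4S)-4-allyl-2-(2-allyl-4,5-dimethoxyphenoxy)-5-[(tert-butyldimethylsilyl)oxy]-2-methoxycyclohexan-1-one
Conditions: tert-butyldimethylsilyl chloride, imidazole, DMF, rt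
Reagents that add atoms: tert-butyldimethylsilyl chloride (CC(C)(C)[Si](C)(C)Cl)
Why: silyl protection of the secondary alcohol under non-acidic conditions, which blocks retro-aldol cleavage in the next step.

Step 10
Reactants: 19 (2R,4S)-4-allyl-2-(2-allyl-4,5-dimethoxyphenoxy)-5-[(tert-butyldimethylsilyl)oxy]-2-methoxycyclohexan-1-one
Product: 21 (4S,6R)-4-allyl-6-(2-allyl-4,5-dimethoxyphenoxy)-3-[(tert-butyldimethylsilyl)oxy]-6-methoxycyclohex-1-en-1-yl trifluoromethanesulfonate, via potassium enolate 20 (not isolated)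
Conditions: KN(SiMe3)2, THF, −78 °C; PhN(SO2CF3)2, −78 to −40 °C
Reagents that add atoms: N-phenylbis(trifluoromethanesulfonimide) (O=S(=O)(N(c1ccccc1)S(=O)(=O)C(F)(F)F)C(F)(F)F)
Why: the ketone can enolise only toward the CH2 group because the other α-carbon is the quaternary ketal, so enolate O-triflation (McMurry-type enol triflate synthesis) fixes the position of the future enol ether.

Step 11
Reactants: 21 (4S,6R)-4-allyl-6-(2-allyl-4,5-dimethoxyphenoxy)-3-[(tert-butyldimethylsilyl)oxy]-6-methoxycyclohex-1-en-1-yl trifluoromethanesulfonate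
Product: 22 (4S,6R)-4-allyl-6-(2-allyl-4,5-dimethoxyphenoxy)-3-hydroxy-6-methoxycyclohex-1-en-1-yl trifluoromethanesulfonate (C3 epimers)
Conditions: Bu4NF, AcOH (1:1), THF, 0 °C to rt
Reagents that add atoms: none
Why: buffered fluoride desilylation, which leaves the enol triflate and the mixed ketal untouched.

Step 12
Reactants: 22 (4S,6R)-4-allyl-6-(2-allyl-4,5-dimethoxyphenoxy)-3-hydroxy-6-methoxycyclohex-1-en-1-yl trifluoromethanesulfonate
Product: 23 (4S,6R)-4-allyl-6-(2-allyl-4,5-dimethoxyphenoxy)-6-methoxy-3-oxocyclohex-1-en-1-yl trifluoromethanesulfonate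
Conditions: Dess–Martin periodinane, pyridine, CH2Cl2, 0 °C
Reagents that add atoms: none
Why: Dess–Martin oxidation of the allylic alcohol under buffered conditions gives the vinylogous acyl triflate with the carbonyl at C1, next to the allyl-bearing carbon.

Step 13
Reactants: 23 (4S,6R)-4-allyl-6-(2-allyl-4,5-dimethoxyphenoxy)-6-methoxy-3-oxocyclohex-1-en-1-yl trifluoromethanesulfonate
Product: 24 (4R,6S)-6-allyl-4-(2-allyl-4,5-dimethoxyphenoxy)-3,4-dimethoxycyclohex-2-en-1-one
Conditions: K2CO3, MeOH, 0 °C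
Reagents that add atoms: methanol (CO)
Why: conjugate addition of methoxide and loss of triflate (addition–elimination on a vinylogous acyl triflate) gives the vinylogous ester with unambiguous regiochemistry under base, where the acid-labile mixed ketal and both stereocentres persist.

**Compound list**
1 | 3,4-dimethoxyphenol | COc1ccc(O)cc1OC | starting material
2 | allyl bromide | C=CCBr | starting material
3 | 4-(allyloxy)-1,2-dimethoxybenzene | C=CCOc1ccc(OC)c(OC)c1 | intermediate
4 | 2-allyl-4,5-dimethoxyphenol | C=CCc1cc(OC)c(OC)cc1O | intermediate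
5 | pent-4-enal | C=CCCC=O | starting material
6 | but-3-en-2-one (methyl vinyl ketone) | CC(=O)C=C | starting material
7 | (2R)-2-allyl-5-oxohexanal | CC(=O)CC[C@H](CC=C)C=O | intermediate
8 | (4R)-4-allyl-3-hydroxycyclohexan-1-one (aldol adduct, C3 epimers) | O=C1CC(O)[C@@H](CC=C)CC1 | intermediate
9 | (4R)-4-allylcyclohex-2-en-1-one | O=C1C=C[C@@H](CC=C)CC1 | intermediate
10 | lithium (4S)-4-allylcyclohexa-1,5-dien-1-olate | [Li+].[O-]C1=CC[C@H](CC=C)C=C1 | intermediate
11 | (S)-[(4-allylcyclohexa-1,5-dien-1-yl)oxy]trimethylsilane | C[Si](C)(C)OC1=CC[C@H](CC=C)C=C1 | intermediate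
12 | (4S)-4-allyl-6-bromocyclohex-2-en-1-one (C6 epimers) | O=C1C=C[C@@H](CC=C)CC1Br | intermediate
13 | (4S)-4-allyl-6-(2-allyl-4,5-dimethoxyphenoxy)cyclohex-2-en-1-one (C6 epimers) | C=CCc1cc(OC)c(OC)cc1OC1C[C@H](CC=C)C=CC1=O | intermediate
14 | lithium (4S)-4-allyl-2-(2-allyl-4,5-dimethoxyphenoxy)cyclohexa-1,5-dien-1-olate | [Li+].[O-]C1=C(Oc2cc(OC)c(OC)cc2CC=C)C[C@H](CC=C)C=C1 | intermediate
15 | (4S)-4-allyl-6-(2-allyl-4,5-dimethoxyphenoxy)-6-chlorocyclohex-2-en-1-one (C6 epimers) | C=CCc1cc(OC)c(OC)cc1OC1(Cl)C[C@H](CC=C)C=CC1=O | intermediate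
16 | (4S,6R)-4-allyl-6-(2-allyl-4,5-dimethoxyphenoxy)-6-methoxycyclohex-2-en-1-one | C=CCc1cc(OC)c(OC)cc1O[C@]1(OC)C[C@H](CC=C)C=CC1=O | intermediate
17 | (2R,4S)-4-allyl-2-(2-allyl-4,5-dimethoxyphenoxy)-2-methoxy-5-(4,4,5,5-tetramethyl-1,3,2-dioxaborolan-2-yl)cyclohexan-1-one (C5 epimers) | C=CCc1cc(OC)c(OC)cc1O[C@]1(OC)C[C@H](CC=C)C(B2OC(C)(C)C(C)(C)O2)CC1=O | intermediate
18 | (2R,4S)-4-allyl-2-(2-allyl-4,5-dimethoxyphenoxy)-5-hydroxy-2-methoxycyclohexan-1-one (C5 epimers) | C=CCc1cc(OC)c(OC)cc1O[C@]1(OC)C[C@H](CC=C)C(O)CC1=O | intermediate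
19 | (2R,4S)-4-allyl-2-(2-allyl-4,5-dimethoxyphenoxy)-5-[(tert-butyldimethylsilyl)oxy]-2-methoxycyclohexan-1-one (C5 epimers) | C=CCc1cc(OC)c(OC)cc1O[C@]1(OC)C[C@H](CC=C)C(O[Si](C)(C)C(C)(C)C)CC1=O | intermediate
20 | potassium (4S,6R)-4-allyl-6-(2-allyl-4,5-dimethoxyphenoxy)-3-[(tert-butyldimethylsilyl)oxy]-6-methoxycyclohex-1-en-1-olate | C=CCc1cc(OC)c(OC)cc1O[C@]1(OC)C[C@H](CC=C)C(O[Si](C)(C)C(C)(C)C)C=C1[O-].[K+] | intermediate
21 | (4S,6R)-4-allyl-6-(2-allyl-4,5-dimethoxyphenoxy)-3-[(tert-butyldimethylsilyl)oxy]-6-methoxycyclohex-1-en-1-yl trifluoromethanesulfonate (C3 epimers) | C=CCc1cc(OC)c(OC)cc1O[C@]1(OC)C[C@H](CC=C)C(O[Si](C)(C)C(C)(C)C)C=C1OS(=O)(=O)C(F)(F)F | intermediate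
22 | (4S,6R)-4-allyl-6-(2-allyl-4,5-dimethoxyphenoxy)-3-hydroxy-6-methoxycyclohex-1-en-1-yl trifluoromethanesulfonate (C3 epimers) | C=CCc1cc(OC)c(OC)cc1O[C@]1(OC)C[C@H](CC=C)C(O)C=C1OS(=O)(=O)C(F)(F)F | intermediate
23 | (4S,6R)-4-allyl-6-(2-allyl-4,5-dimethoxyphenoxy)-6-methoxy-3-oxocyclohex-1-en-1-yl trifluoromethanesulfonate | C=CCc1cc(OC)c(OC)cc1O[C@]1(OC)C[C@H](CC=C)C(=O)C=C1OS(=O)(=O)C(F)(F)F | intermediate
24 | (4R,6S)-6-allyl-4-(2-allyl-4,5-dimethoxyphenoxy)-3,4-dimethoxycyclohex-2-en-1-one | C=CCc1cc(OC)c(OC)cc1O[C@]1(OC)C[C@H](CC=C)C(=O)C=C1OC | target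

**Totals and risks**

Total step count: 13. Longest linear sequence: 11 steps (steps 3 to 13, from 5 and 6); the phenol arm (steps 1 and 2) joins at step 6.

Steps most likely to fail:

Step 6. The α′-bromo enone 12 can lose HBr and tautomerise to a phenol instead of undergoing substitution. The fallback sets out from 9 and comes back at 13 and avoids any alkyl halide. Detrifluoroacetylative diazo transfer (LiN(SiMe3)2 and 2,2,2-trifluoroethyl trifluoroacetate in THF at −78 °C, then CH3SO2N3, Et3N and water in MeCN) passes through (4S)-4-allyl-6-(2,2,2-trifluoroacetyl)cyclohex-2-en-1-one F1 to (4S)-4-allyl-6-diazocyclohex-2-en-1-one F2. Slow addition of F2 to phenol 4 and Rh2(OAc)4 (1 mol%) in CH2Cl2 then gives 13 by carbenoid O–H insertion.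

Step 7. The chloro ketone 15 can lose HCl toward a dienone that aromatises, and the face selectivity of the methanol addition may be only moderate. The fallback sets out from 13 and comes back at 16 and replaces the halide by a stable thio donor. The enolate of 13 (LiN(iPr)2, THF, −78 °C) is sulfenylated with S-phenyl benzenethiosulfonate to (4S)-4-allyl-6-(2-allyl-4,5-dimethoxyphenoxy)-6-(phenylsulfanyl)cyclohex-2-en-1-one F3, which can be purified. F3 is then activated with MeOSO2CF3 and 2,6-di-tert-butyl-4-methylpyridine in MeOH/CH2Cl2 at −40 °C (thioglycoside-type activation) and is captured by methanol through the same aryloxy oxocarbenium ion.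

Step 10. The β-silyloxy enolate 20 can expel silanolate (returning enone 16) before it is triflated. The fallback sets out from 18 and comes back at 24 and needs no enolate. Dess–Martin oxidation of 18 (pyridine, CH2Cl2, 0 °C) gives (4S,6R)-4-allyl-6-(2-allyl-4,5-dimethoxyphenoxy)-6-methoxycyclohexane-1,3-dione F4, which is O-methylated at once with Me3SiCHN2 in MeOH/toluene at 0 °C. The enol oxygen next to the electron-poor ketal carbon is expected to be methylated preferentially, and the regioisomeric enol ether is separated by chromatography.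

**Further compounds**
F1 | step 6 | (4S)-4-allyl-6-(2,2,2-trifluoroacetyl)cyclohex-2-en-1-one (C6 epimers) | O=C(C1C[C@H](CC=C)C=CC1=O)C(F)(F)F
F2 | step 6 | (4S)-4-allyl-6-diazocyclohex-2-en-1-one | [N-]=[N+]=C1C[C@H](CC=C)C=CC1=O
F3 | step 7 | (4S)-4-allyl-6-(2-allyl-4,5-dimethoxyphenoxy)-6-(phenylsulfanyl)cyclohex-2-en-1-one (C6 epimers) | C=CCc1cc(OC)c(OC)cc1OC1(Sc2ccccc2)C[C@H](CC=C)C=CC1=O
F4 | step 10 | (4S,6R)-4-allyl-6-(2-allyl-4,5-dimethoxyphenoxy)-6-methoxycyclohexane-1,3-dione | C=CCc1cc(OC)c(OC)cc1O[C@]1(OC)C[C@H](CC=C)C(=O)CC1=O
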